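## Retrosynthetic overview

1. Pestalone E ⇐ benzophenone carrying four methoxymethyl ethers and a dimethyl acetal ⇐ (oxidation, phenol protection, desilylation) racemic benzhydrol silyl ether in which ring B is already complete.
2. The route rests on ring B: its carbon C1' lies between the oxygen-bearing carbons C2' and C6', with Cl on C3', CH3 on C4' and H on C5'. This is the pattern that a four-carbon chlorovinylketene (C3'–C6') and a two-carbon O-silyl ynol ether (C1', C2') assemble.
3. Ring B ⇐ 2-chloro-3-methylcyclobut-2-en-1-one + ring A propargylic silyl ether carrying a triisopropylsilyloxy alkyne (C1'–C6' and C2'–C3' by ketene–alkyne [2+2], then C5'–C6' by six-electron electrocyclization).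
4. Siloxyalkyne ⇐ terminal alkyne (acetylide oxygenation, O-silylation) ⇐ 2,6-dibromo-3,5-bis(methoxymethoxy)benzaldehyde (acetylide addition, then one bromide → prenyl, the other → masked formyl) ⇐ 3,5-dihydroxybenzaldehyde. Cyclobutenone ⇐ propyne + dichloroketene, 1,3-chlorine shift, zinc monodechlorination.
5. Ring order: ring A is bought; ring B is the only ring made, and it is made in the key step.

Key step: step 12

Assumption: the carbinol stereocentre is carried as a racemate because it is oxidised away in step 15, and commercial 3,5-dihydroxybenzaldehyde serves as the ring A source so that the alkyne can be attached before the second ortho carbonyl carbon exists.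

## Route

Step 1
Reactants: 1 propyne; 2 trichloroacetyl chloride
Product: 4 4,4-dichloro-3-methylcyclobut-2-en-1-one, via dichloroketene 3 (not isolated)
Conditions: propyne (3 equiv, condensed), Zn–Cu couple, Et2O/DME, sealed vessel, 0 °C → rt
Reagents that add atoms: none
Why: Zinc dechlorinates the acid chloride to dichloroketene, which undergoes a thermal ketene–alkyne [2+2] cycloaddition with its carbonyl carbon bonding to the terminal alkyne carbon, while DME ties up ZnCl2 so that the kinetic 4,4-dichloro adduct is retained.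

Step 2
Reactants: 4 4,4-dichloro-3-methylcyclobut-2-en-1-one
Product: 5 racemic 2,4-dichloro-3-methylcyclobut-2-en-1-one
Conditions: ZnCl2 (0.2 equiv), Et2O, reflux
Reagents that add atoms: none
Why: Lewis-acid-assisted ionization of the allylic C4–Cl bond and return of chloride at C2 (allylic 1,3-chlorine shift, known for 4,4-dichlorocyclobutenones) should give the more stable conjugated 2-chloroenone.

Step 3
Reactants: 5 racemic 2,4-dichloro-3-methylcyclobut-2-en-1-one
Product: 6 2-chloro-3-methylcyclobut-2-en-1-one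
Conditions: Zn dust (1.3 equiv), AcOH, EtOH, 0 °C; isolated by careful distillation and kept as a toluene solution (volatile)
Reagents that add atoms: none
Why: Zinc/acetic acid reduction of an α-chloro ketone removes only the sp3-bound, allylic chlorine at C4 through a zinc enolate protonated at C4, the vinylic C2–Cl bond being inert under these conditions.

Step 4
Reactants: 7 3,5-dihydroxybenzaldehyde
Product: 8 3,5-bis(methoxymethoxy)benzaldehyde
Conditions: MOMCl (2.6 equiv), i-Pr2NEt, CH2Cl2, 0 °C → rt
Reagents that add atoms: chloromethyl methyl ether, COCCl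
Why: Base-mediated Williamson O-alkylation of both phenols with the reactive α-chloro ether leaves the aldehyde untouched.

Step 5
Reactants: 8 3,5-bis(methoxymethoxy)benzaldehyde
Product: 9 2,6-dibromo-3,5-bis(methoxymethoxy)benzaldehyde
Conditions: NBS (2.1 equiv), DMF, 0 °C → rt
Reagents that add atoms: N-bromosuccinimide, O=C1CCC(=O)N1Br
Why: Electrophilic aromatic bromination places each bromine para to one ether oxygen and ortho to the other, the position between the two ethers being the slowest site, as in the known 2,6-dihalogenation of 3,5-dialkoxybenzaldehydes.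

Step 6
Reactants: 9 2,6-dibromo-3,5-bis(methoxymethoxy)benzaldehyde
Product: 11 racemic tert-butyl({1-[2,6-dibromo-3,5-bis(methoxymethoxy)phenyl]-3-(trimethylsilyl)prop-2-yn-1-yl}oxy)dimethylsilane, via lithium alkoxide 10 (not isolated)
Conditions: LiC≡CSiMe3 (0.5 M in THF, 1.1 equiv), THF, −78 °C; then t-BuMe2SiOTf (1.5 equiv), −78 → 0 °C
Reagents that add atoms: lithium (trimethylsilyl)acetylide, [Li]C#C[Si](C)(C)C; tert-butyldimethylsilyl trifluoromethanesulfonate, CC(C)(C)[Si](C)(C)OS(=O)(=O)C(F)(F)F
Why: 1,2-Addition of the acetylide to the aldehyde (acetylides do not exchange aryl bromides) gives the racemic propargylic alkoxide, which is O-silylated in the same flask by the silyl triflate.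

Step 7
Reactants: 11 racemic dibromo propargylic silyl ether; 12 prenyl bromide (1-bromo-3-methylbut-2-ene)
Product: 15 racemic tert-butyl({1-[2-bromo-3,5-bis(methoxymethoxy)-6-(3-methylbut-2-en-1-yl)phenyl]-3-(trimethylsilyl)prop-2-yn-1-yl}oxy)dimethylsilane, via aryllithium 13 (not isolated), via arylcopper 14 (not isolated)
Conditions: n-BuLi (1.05 equiv), THF, −78 °C; CuBr·SMe2 (1.1 equiv), −78 → −40 °C; 12 (1.5 equiv), −40 → 0 °C
Reagents that add atoms: none
Why: Bromine–lithium exchange at one of the two equivalent bromides, transmetalation to the arylcopper and SN2 allylation at the primary carbon of prenyl bromide should give the linear prenyl arene, the low temperature suppressing oxygen-to-carbon silyl migration.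

Step 8
Reactants: 15 racemic monobromo prenyl arene
Product: 17 racemic 2-{1-[(tert-butyldimethylsilyl)oxy]-3-(trimethylsilyl)prop-2-yn-1-yl}-4,6-bis(methoxymethoxy)-3-(3-methylbut-2-en-1-yl)benzaldehyde, via aryllithium 16 (not isolated)
Conditions: n-BuLi (1.1 equiv), THF, −78 °C; DMF (3 equiv), −78 → 0 °C; then H2O
Reagents that add atoms: N,N-dimethylformamide, CN(C)C=O
Why: Bromine–lithium exchange followed by formylation of the aryllithium with DMF (Bouveault aldehyde synthesis) installs the future aldehyde carbon, the adduct collapsing to the aldehyde on aqueous quench.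

Step 9
Reactants: 17 racemic aldehyde
Product: 18 racemic tert-butyl({1-[2-(dimethoxymethyl)-3,5-bis(methoxymethoxy)-6-(3-methylbut-2-en-1-yl)phenyl]-3-(trimethylsilyl)prop-2-yn-1-yl}oxy)dimethylsilane
Conditions: HC(OMe)3 (10 equiv), MeOH, pyridinium p-toluenesulfonate (0.1 equiv), rt; Et3N quench; Et3N-deactivated silica
Reagents that add atoms: trimethyl orthoformate, COC(OC)OC; methanol, CO
Why: Mildly acid-catalysed acetalization driven by the orthoformate as water scavenger should leave the aryl methoxymethyl ethers, the hindered secondary silyl ether and the C-silyl alkyne intact.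

Step 10
Reactants: 18 racemic dimethyl acetal
Product: 19 racemic tert-butyl({1-[2-(dimethoxymethyl)-3,5-bis(methoxymethoxy)-6-(3-methylbut-2-en-1-yl)phenyl]prop-2-yn-1-yl}oxy)dimethylsilane
Conditions: K2CO3 (0.3 equiv), MeOH, rt
Reagents that add atoms: none
Why: Methoxide-mediated protodesilylation cleaves only the alkynyl C–Si bond, since O-silyl, acetal and methoxymethyl groups are stable to K2CO3 in methanol.

Step 11
Reactants: 19 racemic terminal alkyne
Product: 22 racemic tert-butyl({1-[2-(dimethoxymethyl)-3,5-bis(methoxymethoxy)-6-(3-methylbut-2-en-1-yl)phenyl]-3-[(triisopropylsilyl)oxy]prop-2-yn-1-yl}oxy)dimethylsilane, via lithium acetylide 20 (not isolated), via lithium ynolate 21 (not isolated)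
Conditions: n-BuLi (1.05 equiv), THF, −78 °C; LiOOt-Bu [t-BuOOH + LiN(SiMe3)2, THF, −78 °C], −78 → 0 °C; i-Pr3SiOTf (1.1 equiv), −78 °C; Et3N, pentane work-up, rapid filtration through Et3N-deactivated silica
Reagents that add atoms: tert-butyl hydroperoxide, CC(C)(C)OO; triisopropylsilyl trifluoromethanesulfonate, CC(C)[Si](C(C)C)(C(C)C)OS(=O)(=O)C(F)(F)F
Why: Electrophilic oxygenation of the lithium acetylide by lithium tert-butyl peroxide (attack on the peroxide oxygen with loss of tert-butoxide) gives the ynolate, which the bulky silyl triflate traps on oxygen, as in established siloxyalkyne syntheses.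

Step 12
Reactants: 22 racemic siloxyalkyne; 6 2-chloro-3-methylcyclobut-2-en-1-one
Product: 27 racemic 2-{[(tert-butyldimethylsilyl)oxy][2-(dimethoxymethyl)-3,5-bis(methoxymethoxy)-6-(3-methylbut-2-en-1-yl)phenyl]methyl}-4-chloro-5-methyl-3-[(triisopropylsilyl)oxy]phenol, via chlorovinylketene 23 (not isolated), via vinylcyclobutenone 24 (not isolated), via dienylketene 25 (not isolated), via cyclohexadienone 26 (not isolated)
Conditions: 6 (1.5 equiv), toluene (0.5 M), sealed tube, 80 °C then 110 °C
Reagents that add atoms: none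
Why: Heating opens 6 by four-electron electrocyclic ring opening to chlorovinylketene 23, whose electrophilic carbonyl carbon is attacked by the nucleophilic, carbinol-bearing carbon of the O-silyl ynol ether in a [2+2] cycloaddition that forms C1'–C6' and C2'–C3' and gives vinylcyclobutenone 24. A second four-electron opening gives dienylketene 25, and ring B is closed by thermal disrotatory six-electron electrocyclization between the ketene carbon and the terminal CH2 (C5'–C6'), after which cyclohexadienone 26 tautomerizes to the phenol. The closest known reaction is the Danheiser benzannulation of cyclobutenones with siloxyalkynes, which gives resorcinol monosilyl ethers. No stereocentre is created in ring B, the racemic carbinol centre is a spectator, and the diastereomers of 24 converge. The step needs regiocontrol in the ketene–alkyne union, secured by the polarization of the siloxyalkyne, chemoselectivity over the prenyl double bond, secured by the far higher nucleophilicity of the ynol ether, and inward rotation of the isopropenyl group when 24 opens, secured by the outward preference of the chlorine donor and the reversibility of that opening. An excess of the volatile cyclobutenone offsets the steric shielding of the alkyne terminus.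

Step 13
Reactants: 27 racemic resorcinol monosilyl ether
Product: 28 racemic 4-chloro-2-{[2-(dimethoxymethyl)-3,5-bis(methoxymethoxy)-6-(3-methylbut-2-en-1-yl)phenyl](hydroxy)methyl}-5-methylbenzene-1,3-diol
Conditions: Bu4NF (4 equiv), AcOH (2 equiv), THF, 0 °C → rt
Reagents that add atoms: none
Why: Fluoride-mediated desilylation cleaves both Si–O bonds (the aryl silyl ether fast, the hindered benzhydryl silyl ether more slowly), the acetic acid buffer keeping the medium near neutral so that the acetal, the methoxymethyl ethers and the ortho-hydroxybenzhydrol survive.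

Step 14
Reactants: 28 racemic triol
Product: 29 racemic [3-chloro-2,6-bis(methoxymethoxy)-4-methylphenyl][2-(dimethoxymethyl)-3,5-bis(methoxymethoxy)-6-(3-methylbut-2-en-1-yl)phenyl]methanol
Conditions: MOMCl (2.5 equiv), K2CO3 (4 equiv), acetone, rt
Reagents that add atoms: chloromethyl methyl ether, COCCl
Why: Chemoselective Williamson O-alkylation of the two phenoxides formed by K2CO3, the hindered secondary benzhydrol not being deprotonated under these conditions.

Step 15
Reactants: 29 racemic benzhydrol
Product: 30 [3-chloro-2,6-bis(methoxymethoxy)-4-methylphenyl][2-(dimethoxymethyl)-3,5-bis(methoxymethoxy)-6-(3-methylbut-2-en-1-yl)phenyl]methanone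
Conditions: Dess–Martin periodinane (1.5 equiv), NaHCO3 (5 equiv), CH2Cl2, 0 °C → rt
Reagents that add atoms: none
Why: Dess–Martin oxidation of the secondary benzhydrol gives the diaryl ketone under bicarbonate buffering, which the alkene, the acetal and the acetal-type ethers tolerate.

Step 16
Reactants: 30 protected benzophenone
Product: 32 pestalone E, via tetraphenol dimethyl acetal 31 (not isolated)
Conditions: HCl (1.25 M in MeOH), 0 °C → rt; then THF/H2O (1:1), rt; neutral work-up without base
Reagents that add atoms: water, O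
Why: Acid-catalysed methanolysis of the four aryl methoxymethyl ethers (formaldehyde trapped as dimethoxymethane) is followed by aqueous hydrolysis of the dimethyl acetal, and the phenol next to the prenyl group is para to the formyl group and hence a poor nucleophile, which should disfavour chroman formation at room temperature.

## Compound list

1 | propyne | CC#C | starting material
2 | trichloroacetyl chloride | O=C(Cl)C(Cl)(Cl)Cl | starting material
3 | dichloroketene (not isolated) | O=C=C(Cl)Cl | intermediate
4 | 4,4-dichloro-3-methylcyclobut-2-en-1-one | CC1=CC(=O)C1(Cl)Cl | intermediate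
5 | racemic 2,4-dichloro-3-methylcyclobut-2-en-1-one | CC1=C(Cl)C(=O)C1Cl | intermediate
6 | 2-chloro-3-methylcyclobut-2-en-1-one | CC1=C(Cl)C(=O)C1 | intermediate
7 | 3,5-dihydroxybenzaldehyde | O=Cc1cc(O)cc(O)c1 | starting material
8 | 3,5-bis(methoxymethoxy)benzaldehyde | O=Cc1cc(OCOC)cc(OCOC)c1 | intermediate
9 | 2,6-dibromo-3,5-bis(methoxymethoxy)benzaldehyde | O=Cc1c(Br)c(OCOC)cc(OCOC)c1Br | intermediate
10 | racemic lithium 1-[2,6-dibromo-3,5-bis(methoxymethoxy)phenyl]-3-(trimethylsilyl)prop-2-yn-1-olate (not isolated) | [Li]OC(C#C[Si](C)(C)C)c1c(Br)c(OCOC)cc(OCOC)c1Br | intermediate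
11 | racemic tert-butyl({1-[2,6-dibromo-3,5-bis(methoxymethoxy)phenyl]-3-(trimethylsilyl)prop-2-yn-1-yl}oxy)dimethylsilane | CC(C)(C)[Si](C)(C)OC(C#C[Si](C)(C)C)c1c(Br)c(OCOC)cc(OCOC)c1Br | intermediate
12 | prenyl bromide (1-bromo-3-methylbut-2-ene) | CC(C)=CCBr | starting material
13 | racemic {3-bromo-2-[1-(tert-butyldimethylsilyloxy)-3-(trimethylsilyl)prop-2-yn-1-yl]-4,6-bis(methoxymethoxy)phenyl}lithium (not isolated) | [Li]c1c(OCOC)cc(OCOC)c(Br)c1C(O[Si](C)(C)C(C)(C)C)C#C[Si](C)(C)C | intermediate
14 | racemic {3-bromo-2-[1-(tert-butyldimethylsilyloxy)-3-(trimethylsilyl)prop-2-yn-1-yl]-4,6-bis(methoxymethoxy)phenyl}copper (not isolated) | [Cu]c1c(OCOC)cc(OCOC)c(Br)c1C(O[Si](C)(C)C(C)(C)C)C#C[Si](C)(C)C | intermediate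
15 | racemic tert-butyl({1-[2-bromo-3,5-bis(methoxymethoxy)-6-(3-methylbut-2-en-1-yl)phenyl]-3-(trimethylsilyl)prop-2-yn-1-yl}oxy)dimethylsilane | CC(C)=CCc1c(OCOC)cc(OCOC)c(Br)c1C(O[Si](C)(C)C(C)(C)C)C#C[Si](C)(C)C | intermediate
16 | racemic {2-[1-(tert-butyldimethylsilyloxy)-3-(trimethylsilyl)prop-2-yn-1-yl]-4,6-bis(methoxymethoxy)-3-(3-methylbut-2-en-1-yl)phenyl}lithium (not isolated) | CC(C)=CCc1c(OCOC)cc(OCOC)c([Li])c1C(O[Si](C)(C)C(C)(C)C)C#C[Si](C)(C)C | intermediate
17 | racemic 2-{1-[(tert-butyldimethylsilyl)oxy]-3-(trimethylsilyl)prop-2-yn-1-yl}-4,6-bis(methoxymethoxy)-3-(3-methylbut-2-en-1-yl)benzaldehyde | CC(C)=CCc1c(OCOC)cc(OCOC)c(C=O)c1C(O[Si](C)(C)C(C)(C)C)C#C[Si](C)(C)C | intermediate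
18 | racemic tert-butyl({1-[2-(dimethoxymethyl)-3,5-bis(methoxymethoxy)-6-(3-methylbut-2-en-1-yl)phenyl]-3-(trimethylsilyl)prop-2-yn-1-yl}oxy)dimethylsilane | CC(C)=CCc1c(OCOC)cc(OCOC)c(C(OC)OC)c1C(O[Si](C)(C)C(C)(C)C)C#C[Si](C)(C)C | intermediate
19 | racemic tert-butyl({1-[2-(dimethoxymethyl)-3,5-bis(methoxymethoxy)-6-(3-methylbut-2-en-1-yl)phenyl]prop-2-yn-1-yl}oxy)dimethylsilane | CC(C)=CCc1c(OCOC)cc(OCOC)c(C(OC)OC)c1C(O[Si](C)(C)C(C)(C)C)C#C | intermediate
20 | racemic lithium acetylide of 19 (not isolated) | CC(C)=CCc1c(OCOC)cc(OCOC)c(C(OC)OC)c1C(O[Si](C)(C)C(C)(C)C)C#C[Li] | intermediate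
21 | racemic lithium 3-[(tert-butyldimethylsilyl)oxy]-3-[2-(dimethoxymethyl)-3,5-bis(methoxymethoxy)-6-(3-methylbut-2-en-1-yl)phenyl]prop-1-yn-1-olate (not isolated) | CC(C)=CCc1c(OCOC)cc(OCOC)c(C(OC)OC)c1C(O[Si](C)(C)C(C)(C)C)C#CO[Li] | intermediate
22 | racemic tert-butyl({1-[2-(dimethoxymethyl)-3,5-bis(methoxymethoxy)-6-(3-methylbut-2-en-1-yl)phenyl]-3-[(triisopropylsilyl)oxy]prop-2-yn-1-yl}oxy)dimethylsilane | CC(C)=CCc1c(OCOC)cc(OCOC)c(C(OC)OC)c1C(O[Si](C)(C)C(C)(C)C)C#CO[Si](C(C)C)(C(C)C)C(C)C | intermediate
23 | 2-chloro-3-methylbuta-1,3-dien-1-one (chlorovinylketene; not isolated) | C=C(C)C(Cl)=C=O | intermediate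
24 | 4-chloro-4-(prop-1-en-2-yl)-3-[(triisopropylsilyl)oxy]cyclobut-2-en-1-one bearing at C2 the (tert-butyldimethylsilyl)oxy[2-(dimethoxymethyl)-3,5-bis(methoxymethoxy)-6-(3-methylbut-2-en-1-yl)phenyl]methyl group (diastereomer mixture; not isolated) | CC(C)=CCc1c(OCOC)cc(OCOC)c(C(OC)OC)c1C(O[Si](C)(C)C(C)(C)C)C1=C(O[Si](C(C)C)(C(C)C)C(C)C)C(Cl)(C(C)=C)C1=O | intermediate
25 | 4-chloro-5-methyl-3-[(triisopropylsilyl)oxy]hexa-1,3,5-trien-1-one bearing the same silyloxy(aryl)methyl group at C2, isopropenyl cis to the ketene-bearing carbon (racemic; not isolated) | CC(C)=CCc1c(OCOC)cc(OCOC)c(C(OC)OC)c1C(O[Si](C)(C)C(C)(C)C)C(=C=O)/C(O[Si](C(C)C)(C(C)C)C(C)C)=C(Cl)\C(C)=C | intermediate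
26 | 4-chloro-5-methyl-3-[(triisopropylsilyl)oxy]cyclohexa-2,4-dien-1-one bearing the same silyloxy(aryl)methyl group at C2 (racemic; not isolated) | CC(C)=CCc1c(OCOC)cc(OCOC)c(C(OC)OC)c1C(O[Si](C)(C)C(C)(C)C)C1=C(O[Si](C(C)C)(C(C)C)C(C)C)C(Cl)=C(C)CC1=O | intermediate
27 | racemic 2-{[(tert-butyldimethylsilyl)oxy][2-(dimethoxymethyl)-3,5-bis(methoxymethoxy)-6-(3-methylbut-2-en-1-yl)phenyl]methyl}-4-chloro-5-methyl-3-[(triisopropylsilyl)oxy]phenol | CC(C)=CCc1c(OCOC)cc(OCOC)c(C(OC)OC)c1C(O[Si](C)(C)C(C)(C)C)c1c(O)cc(C)c(Cl)c1O[Si](C(C)C)(C(C)C)C(C)C | intermediate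
28 | racemic 4-chloro-2-{[2-(dimethoxymethyl)-3,5-bis(methoxymethoxy)-6-(3-methylbut-2-en-1-yl)phenyl](hydroxy)methyl}-5-methylbenzene-1,3-diol | CC(C)=CCc1c(OCOC)cc(OCOC)c(C(OC)OC)c1C(O)c1c(O)cc(C)c(Cl)c1O | intermediate
29 | racemic [3-chloro-2,6-bis(methoxymethoxy)-4-methylphenyl][2-(dimethoxymethyl)-3,5-bis(methoxymethoxy)-6-(3-methylbut-2-en-1-yl)phenyl]methanol | CC(C)=CCc1c(OCOC)cc(OCOC)c(C(OC)OC)c1C(O)c1c(OCOC)cc(C)c(Cl)c1OCOC | intermediate
30 | [3-chloro-2,6-bis(methoxymethoxy)-4-methylphenyl][2-(dimethoxymethyl)-3,5-bis(methoxymethoxy)-6-(3-methylbut-2-en-1-yl)phenyl]methanone | CC(C)=CCc1c(OCOC)cc(OCOC)c(C(OC)OC)c1C(=O)c1c(OCOC)cc(C)c(Cl)c1OCOC | intermediate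
31 | (3-chloro-2,6-dihydroxy-4-methylphenyl)[2-(dimethoxymethyl)-3,5-dihydroxy-6-(3-methylbut-2-en-1-yl)phenyl]methanone (not isolated) | CC(C)=CCc1c(O)cc(O)c(C(OC)OC)c1C(=O)c1c(O)cc(C)c(Cl)c1O | intermediate
32 | pestalone E, 2-(3-chloro-2,6-dihydroxy-4-methylbenzoyl)-4,6-dihydroxy-3-(3-methylbut-2-en-1-yl)benzaldehyde | CC(C)=CCc1c(O)cc(O)c(C=O)c1C(=O)c1c(O)cc(C)c(Cl)c1O | target

## Step count and risks

Total step count: 16 (steps 1–3 for the cyclobutenone, steps 4–11 for the siloxyalkyne, step 12 for the union, steps 13–16 for the end game).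
Longest linear sequence: 13 steps (steps 4–16, from 3,5-dihydroxybenzaldehyde).

Steps most likely to fail:

1. Step 12 (key step). What may go wrong: the doubly allylic tertiary C–Cl bond of the [2+2] adduct may ionize, or the chlorovinylketene may oligomerize, before the cascade reaches the electrocyclization, and the product phenol may be acylated by excess ketene. Fallback, setting out from 4 and 22 and returning at 28: the chlorine is left out of the cycloaddition partner and introduced afterwards. Exhaustive dechlorination of 4 (Zn dust, AcOH, TMEDA, EtOH, 0 °C → rt) gives 3-methylcyclobut-2-en-1-one F1, the classical substrate of this benzannulation. Heating F1 with 22 in toluene (80 → 110 °C) should give the chlorine-free resorcinol monosilyl ether F2. Bu4NF/AcOH in THF then gives the chlorine-free triol F3, whose free resorcinol ring is locally symmetric (C3' and C5' equivalent). One equivalent of N-chlorosuccinimide in MeCN at −20 °C should chlorinate this most electron-rich ring once, ortho to one hydroxyl and para to the other, to give 28.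

2. Step 11. What may go wrong: oxygen transfer from the peroxide to the hindered, propargylically oxygenated acetylide may be incomplete, so that the alkyne is recovered or silylated on carbon. Fallback, setting out from 19 and returning at 22: oxygen is delivered from a hypervalent iodine carboxylate instead of a peroxide. Lithium acetylide 20 (n-BuLi, THF, −78 °C) is treated with [bis(benzoyloxy)iodo]benzene, PhI(O2CPh)2 (−78 °C → rt), to give the alkynyl benzoate F4. MeLi (2 equiv, THF, −78 °C) cleaves this ynol ester, as enol esters are cleaved to enolates, to give ynolate 21, which is silylated with i-Pr3SiOTf as in step 11 to give 22.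

3. Step 16. What may go wrong: under protic acid the C5 phenol may cyclize onto the prenyl double bond (chroman formation), HCl or methanol may add across that double bond, and liberated formaldehyde equivalents may alkylate the free resorcinol ring. Fallback, setting out from 30 and returning at 32: the Brønsted-acid solvolysis is replaced by aprotic silyl transfer. Me3SiOTf (10 equiv) with 2,2'-bipyridyl (15 equiv) in MeCN (0 °C → rt) converts aryl methoxymethyl ethers into aryl trimethylsilyl ethers and activates the dimethyl acetal, which releases the aldehyde on addition of water. This gives the tetrakis(trimethylsilyl) ether of pestalone E F5, whose aryl Si–O bonds hydrolyse at neutral pH (THF/H2O, rt) to give 32.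

Further compounds
F1 | step 12 | 3-methylcyclobut-2-en-1-one | CC1=CC(=O)C1
F2 | step 12 | racemic 2-{[(tert-butyldimethylsilyl)oxy][2-(dimethoxymethyl)-3,5-bis(methoxymethoxy)-6-(3-methylbut-2-en-1-yl)phenyl]methyl}-5-methyl-3-[(triisopropylsilyl)oxy]phenol | CC(C)=CCc1c(OCOC)cc(OCOC)c(C(OC)OC)c1C(O[Si](C)(C)C(C)(C)C)c1c(O)cc(C)cc1O[Si](C(C)C)(C(C)C)C(C)C
F3 | step 12 | racemic 2-{[2-(dimethoxymethyl)-3,5-bis(methoxymethoxy)-6-(3-methylbut-2-en-1-yl)phenyl](hydroxy)methyl}-5-methylbenzene-1,3-diol | CC(C)=CCc1c(OCOC)cc(OCOC)c(C(OC)OC)c1C(O)c1c(O)cc(C)cc1O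
F4 | step 11 | racemic 3-[(tert-butyldimethylsilyl)oxy]-3-[2-(dimethoxymethyl)-3,5-bis(methoxymethoxy)-6-(3-methylbut-2-en-1-yl)phenyl]prop-1-yn-1-yl benzoate | CC(C)=CCc1c(OCOC)cc(OCOC)c(C(OC)OC)c1C(O[Si](C)(C)C(C)(C)C)C#COC(=O)c1ccccc1
F5 | step 16 | 2-{3-chloro-4-methyl-2,6-bis[(trimethylsilyl)oxy]benzoyl}-3-(3-methylbut-2-en-1-yl)-4,6-bis[(trimethylsilyl)oxy]benzaldehyde | CC(C)=CCc1c(O[Si](C)(C)C)cc(O[Si](C)(C)C)c(C=O)c1C(=O)c1c(O[Si](C)(C)C)cc(C)c(Cl)c1O[Si](C)(C)C
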